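**Retrosynthetic overview**

Ring atoms: C1 = oxirane carbon carrying CH2OBz, C2 = CHOH, C3 = CHOBz, C4=C5, C6 = oxirane CH. The target goes back, by O-acylation and PMB removal, to the anti-epoxide of the C1=C6 bond of a 2,3-cis-dioxygenated cyclohexa-1(6),4-diene, and that diene to a cyclohex-5-ene-1,3-diol by 1,4-dehydration.
Key disconnection: C3–C4 and C6–C1 of that cyclohexenediol are cut together. C3 becomes the aldehyde carbon and C1 the ketone carbon of a 2,4-dialkoxy-3-oxobutanal; C4–C5–C6 becomes one chiral 1-bromoallyl boronate, which allylborates through C4 and then closes by Nozaki–Hiyama–Kishi addition through C6.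
Enabling feature: in the carbocycle the two oxygen-bearing carbons C3 (secondary) and C1 (fully substituted, also a member of the oxirane ring) lie 1,5 to each other across the three CH carbons C4, C5 and C6, so both ring bonds to that three-carbon bridge are carbonyl-addition bonds.
Ring order: the six-membered carbocycle is formed in the key step; the oxirane is formed afterwards on the C1=C6 double bond.

Key step: step 6

Assumption: keto aldehyde 6 is stereochemically labile at its alkoxy-bearing carbon (fast keto–enol exchange, mainly enol), so it is drawn without configuration and this centre is fixed only in step 6.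

**Route**

Step 1
Reactants: 1 (±)-epichlorohydrin; 2 4-methoxybenzyl alcohol (2 equiv)
Product: 3 1,3-bis[(4-methoxybenzyl)oxy]propan-2-ol
Conditions: NaH, DMF, 0 °C to 60 °C
Reagents that add atoms: none
Why: Williamson-type sequence; the alkoxide opens the epoxide, the chlorohydrin alkoxide recloses to the glycidyl ether and a second alkoxide opens it at the terminal carbon, so the symmetric 1,3-diether should result.

Step 2
Reactants: 3 1,3-bis[(4-methoxybenzyl)oxy]propan-2-ol
Product: 4 1,3-bis[(4-methoxybenzyl)oxy]propan-2-one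
Conditions: Dess–Martin periodinane, NaHCO3, CH2Cl2, rt
Reagents that add atoms: none
Why: Dess–Martin oxidation of a secondary alcohol; PMB ethers are inert to it.

Step 3
Reactants: 4 1,3-bis[(4-methoxybenzyl)oxy]propan-2-one; 5 ethyl formate
Product: 6 2,4-bis[(4-methoxybenzyl)oxy]-3-oxobutanal
Conditions: NaH, THF, 0 °C to rt; then AcOH
Reagents that add atoms: none
Why: crossed Claisen condensation (C-formylation); the ketone is symmetric so only one constitution can form, and the stabilised product enolate should prevent a second formylation.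

Step 4
Reactants: 7 dibutyl vinylboronate; 8 (1S,2S)-1,2-dicyclohexylethane-1,2-diol
Product: 9 (4S,5S)-4,5-dicyclohexyl-2-ethenyl-1,3,2-dioxaborolane
Conditions: pentane, 4 Å molecular sieves, rt; butanol removed under reduced pressure
Reagents that add atoms: none
Why: boronic ester transesterification, driven by the chelating diol and removal of butanol.

Step 5
Reactants: 9 (4S,5S)-4,5-dicyclohexyl-2-ethenyl-1,3,2-dioxaborolane; 10 dibromomethane
Product: 12 (4S,5S)-2-[(1R)-1-bromoprop-2-en-1-yl]-4,5-dicyclohexyl-1,3,2-dioxaborolane, via lithium borate complex 11 (not isolated)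
Conditions: LiN(iPr)2, THF, −78 °C; ZnCl2, −78 °C to rt
Reagents that add atoms: none
Why: Matteson homologation; (dibromomethyl)lithium adds to boron and the vinyl group migrates with loss of one bromide, the C2-symmetric (S,S)-diol being expected to select the bromide that leaves and so set the (R) α-carbon.

Step 6
Reactants: 6 2,4-bis[(4-methoxybenzyl)oxy]-3-oxobutanal; 12 (4S,5S)-2-[(1R)-1-bromoprop-2-en-1-yl]-4,5-dicyclohexyl-1,3,2-dioxaborolane
Product: 14 (1S,2S)-2-[(4-methoxybenzyl)oxy]-3-{[(4-methoxybenzyl)oxy]methyl}cyclohex-4-ene-1,3-diol (both C3 epimers), via bromoalkenyl keto borate 13 (not isolated)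
Conditions: 4 Å molecular sieves, CH2Cl2, 0 °C to rt; then CrCl2, NiCl2 (cat.), DMF, rt; aqueous work-up
Reagents that add atoms: none
Why: The keto tautomer of 6 should be allylated at its aldehyde carbon C3 by 12 through a closed six-membered chair transition state (C4 bonds to C3, boron passes to oxygen, the double bond moves to C5=C6); once CrCl2/NiCl2 is added, zerovalent nickel inserts into the C6–Br bond, the alkenyl group passes to trivalent chromium and adds to the C1 ketone. The closest known reaction types are the α-haloallylboration of aldehydes with chirality transfer from the α-carbon and the intramolecular Nozaki–Hiyama–Kishi addition of alkenyl bromides to ketones. The carbocycle closes by 6-exo-trig addition of the alkenylchromium carbon C6 to the C1 carbonyl, which needs the Z bromoalkene; that geometry follows from the axial position of bromine in the allylboration chair. C3 is set by the (R) α-carbon of 12 (aldehyde substituent equatorial, bromine axial, giving 3S); C2, which equilibrates through the enol of 6, is set in the same addition by Felkin–Anh matching (2,3-anti, a dynamic kinetic resolution); the C1 carbinol centre is not controlled and is erased in step 8. The step needs aldehyde-over-ketone selectivity in the first bond formation, secured because allylboronic esters do not add to ketones at room temperature, so the ketone reacts only later and intramolecularly.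

Step 7
Reactants: 14 (1S,2S)-2-[(4-methoxybenzyl)oxy]-3-{[(4-methoxybenzyl)oxy]methyl}cyclohex-4-ene-1,3-diol
Product: 15 (1S,6S)-5-hydroxy-6-[(4-methoxybenzyl)oxy]-5-{[(4-methoxybenzyl)oxy]methyl}cyclohex-3-en-1-yl benzoate (both C5 epimers)
Conditions: BzCl, pyridine, DMAP (cat.), CH2Cl2, 0 °C
Reagents that add atoms: benzoyl chloride, O=C(Cl)c1ccccc1
Why: O-acylation; the secondary C3 hydroxyl should react while the tertiary allylic C1 hydroxyl stays free.

Step 8
Reactants: 15 (1S,6S)-5-hydroxy-6-[(4-methoxybenzyl)oxy]-5-{[(4-methoxybenzyl)oxy]methyl}cyclohex-3-en-1-yl benzoate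
Product: 18 (1S,6R)-6-[(4-methoxybenzyl)oxy]-5-{[(4-methoxybenzyl)oxy]methyl}cyclohexa-2,4-dien-1-yl benzoate, via allylic sulfenate 16 (not isolated), via allylic sulfoxide 17 (not isolated)
Conditions: 2,4-dinitrobenzenesulfenyl chloride, Et3N, CH2Cl2, 0 °C to rt
Reagents that add atoms: none
Why: 1,4-dehydration of an allylic alcohol; the sulfenate of the tertiary alcohol undergoes a [2,3]-sigmatropic (Mislow–Evans-type) shift that puts sulfur on C5, and syn-elimination of the electron-poor sulfoxide can only take a hydrogen from C4, giving the C4=C5/C6=C1 diene and erasing the uncontrolled C1 centre.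

Step 9
Reactants: 18 (1S,6R)-6-[(4-methoxybenzyl)oxy]-5-{[(4-methoxybenzyl)oxy]methyl}cyclohexa-2,4-dien-1-yl benzoate
Product: 19 (1S,4S,5S,6S)-5-[(4-methoxybenzyl)oxy]-6-{[(4-methoxybenzyl)oxy]methyl}-7-oxabicyclo[4.1.0]hept-2-en-4-yl benzoate
Conditions: mCPBA, NaHCO3, CH2Cl2, −20 °C to 0 °C
Reagents that add atoms: mCPBA, O=C(OO)c1cccc(Cl)c1
Why: Prilezhaev epoxidation; the trisubstituted C1=C6 bond is more electron-rich than C4=C5 (which carries the allylic benzoate), and the peracid should approach anti to the two cis oxygen substituents at C2 and C3, setting C1 and C6.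

Step 10
Reactants: 19 (1S,4S,5S,6S)-5-[(4-methoxybenzyl)oxy]-6-{[(4-methoxybenzyl)oxy]methyl}-7-oxabicyclo[4.1.0]hept-2-en-4-yl benzoate
Product: 20 (1S,4S,5S,6R)-5-hydroxy-6-(hydroxymethyl)-7-oxabicyclo[4.1.0]hept-2-en-4-yl benzoate
Conditions: DDQ, CH2Cl2/aqueous pH 7 buffer, 0 °C to rt
Reagents that add atoms: none
Why: oxidative cleavage of both PMB ethers under neutral conditions that the vinyl oxirane and the allylic benzoate should tolerate.

Step 11
Reactants: 20 (1S,4S,5S,6R)-5-hydroxy-6-(hydroxymethyl)-7-oxabicyclo[4.1.0]hept-2-en-4-yl benzoate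
Product: 21 [(1S,4S,5S,6R)-4-(benzoyloxy)-5-hydroxy-7-oxabicyclo[4.1.0]hept-2-en-6-yl]methyl benzoate
Conditions: BzCl (1 equiv), 2,4,6-collidine, CH2Cl2, −40 °C to −20 °C
Reagents that add atoms: benzoyl chloride, O=C(Cl)c1ccccc1
Why: selective O-acylation of the primary hydroxyl over the hindered secondary C2 hydroxyl; low temperature and a weak base should suppress benzoyl migration between O3 and O2.

**Compound list**

1 | (±)-epichlorohydrin | ClCC1CO1 | starting material
2 | 4-methoxybenzyl alcohol | COc1ccc(CO)cc1 | starting material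
3 | 1,3-bis[(4-methoxybenzyl)oxy]propan-2-ol | COc1ccc(COCC(O)COCc2ccc(OC)cc2)cc1 | intermediate
4 | 1,3-bis[(4-methoxybenzyl)oxy]propan-2-one | COc1ccc(COCC(=O)COCc2ccc(OC)cc2)cc1 | intermediate
5 | ethyl formate | CCOC=O | starting material
6 | 2,4-bis[(4-methoxybenzyl)oxy]-3-oxobutanal (C2 labile, mainly enol) | COc1ccc(COCC(=O)C(OCc2ccc(OC)cc2)C=O)cc1 | intermediate
7 | dibutyl vinylboronate | C=CB(OCCCC)OCCCC | starting material
8 | (1S,2S)-1,2-dicyclohexylethane-1,2-diol | O[C@@H](C1CCCCC1)[C@@H](O)C1CCCCC1 | starting material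
9 | (4S,5S)-4,5-dicyclohexyl-2-ethenyl-1,3,2-dioxaborolane | C=CB1O[C@@H](C2CCCCC2)[C@H](C2CCCCC2)O1 | intermediate
10 | dibromomethane | BrCBr | starting material
11 | lithium (4S,5S)-4,5-dicyclohexyl-2-(dibromomethyl)-2-ethenyl-1,3,2-dioxaborolan-2-uide | [Li+].C=C[B-]1(C(Br)Br)O[C@@H](C2CCCCC2)[C@H](C2CCCCC2)O1 | intermediate
12 | (4S,5S)-2-[(1R)-1-bromoprop-2-en-1-yl]-4,5-dicyclohexyl-1,3,2-dioxaborolane | C=C[C@H](Br)B1O[C@@H](C2CCCCC2)[C@H](C2CCCCC2)O1 | intermediate
13 | (4S,5S)-2-{[(3S,4S,6Z)-7-bromo-1,3-bis[(4-methoxybenzyl)oxy]-2-oxohept-6-en-4-yl]oxy}-4,5-dicyclohexyl-1,3,2-dioxaborolane | COc1ccc(COCC(=O)[C@@H](OCc2ccc(OC)cc2)[C@H](C/C=C\Br)OB2O[C@@H](C3CCCCC3)[C@H](C3CCCCC3)O2)cc1 | intermediate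
14 | (1S,2S)-2-[(4-methoxybenzyl)oxy]-3-{[(4-methoxybenzyl)oxy]methyl}cyclohex-4-ene-1,3-diol (both C3 epimers) | COc1ccc(COCC2(O)C=CC[C@H](O)[C@@H]2OCc2ccc(OC)cc2)cc1 | intermediate
15 | (1S,6S)-5-hydroxy-6-[(4-methoxybenzyl)oxy]-5-{[(4-methoxybenzyl)oxy]methyl}cyclohex-3-en-1-yl benzoate (both C5 epimers) | COc1ccc(COCC2(O)C=CC[C@H](OC(=O)c3ccccc3)[C@@H]2OCc2ccc(OC)cc2)cc1 | intermediate
16 | 2,4-dinitrobenzenesulfenate ester of the tertiary alcohol of 15 | COc1ccc(COCC2(OSc3ccc(cc3[N+](=O)[O-])[N+](=O)[O-])C=CC[C@H](OC(=O)c3ccccc3)[C@@H]2OCc2ccc(OC)cc2)cc1 | intermediate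
17 | (1S,2R)-5-[(2,4-dinitrophenyl)sulfinyl]-2-[(4-methoxybenzyl)oxy]-3-{[(4-methoxybenzyl)oxy]methyl}cyclohex-3-en-1-yl benzoate (C5 and sulfur unassigned) | COc1ccc(COCC2=CC(S(=O)c3ccc(cc3[N+](=O)[O-])[N+](=O)[O-])C[C@H](OC(=O)c3ccccc3)[C@@H]2OCc2ccc(OC)cc2)cc1 | intermediate
18 | (1S,6R)-6-[(4-methoxybenzyl)oxy]-5-{[(4-methoxybenzyl)oxy]methyl}cyclohexa-2,4-dien-1-yl benzoate | COc1ccc(COCC2=CC=C[C@H](OC(=O)c3ccccc3)[C@@H]2OCc2ccc(OC)cc2)cc1 | intermediate
19 | (1S,4S,5S,6S)-5-[(4-methoxybenzyl)oxy]-6-{[(4-methoxybenzyl)oxy]methyl}-7-oxabicyclo[4.1.0]hept-2-en-4-yl benzoate | COc1ccc(COC[C@]23O[C@H]2C=C[C@H](OC(=O)c2ccccc2)[C@@H]3OCc2ccc(OC)cc2)cc1 | intermediate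
20 | (1S,4S,5S,6R)-5-hydroxy-6-(hydroxymethyl)-7-oxabicyclo[4.1.0]hept-2-en-4-yl benzoate | OC[C@]12O[C@H]1C=C[C@H](OC(=O)c1ccccc1)[C@@H]2O | intermediate
21 | [(1S,4S,5S,6R)-4-(benzoyloxy)-5-hydroxy-7-oxabicyclo[4.1.0]hept-2-en-6-yl]methyl benzoate | O=C(OC[C@]12O[C@H]1C=C[C@H](OC(=O)c1ccccc1)[C@@H]2O)c1ccccc1 | target

**Step count and risks**

Total step count: 11. Longest linear sequence: 9 steps (steps 1, 2, 3, 6, 7, 8, 9, 10, 11); steps 4 and 5 make the second fragment.

Steps most likely to fail:

Step 6. The enol-rich keto aldehyde 6 may transfer boron to its enol oxygen instead of being allylated. Equilibration at C2 may also be slower than allylation, or the Felkin–Anh preference weak, so that the 2,3-cis relationship is lost; the alkenyl bromide may be reduced instead of cyclising.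

Step 8. The sulfenate may not rearrange and eliminate cleanly, the anisyl rings may be sulfenylated, or the amine base may cause loss of benzoic acid from the diene with aromatisation. The fallback sets out from compound 15 and comes back at compound 18. A 1,3-transposition of the tertiary allylic alcohol catalysed by O3ReOSiPh3 should give the secondary allylic alcohol (1S,2R)-5-hydroxy-2-[(4-methoxybenzyl)oxy]-3-{[(4-methoxybenzyl)oxy]methyl}cyclohex-3-en-1-yl benzoate F1, and syn-dehydration with the Burgess reagent toward C4 should give 18.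

Step 9. Site selectivity between the two ring double bonds or facial selectivity of the peracid may be poor, or over-oxidation may occur. The fallback sets out from compound 18 and comes back at compound 20. Both PMB ethers are removed first with DDQ to give (1S,6R)-6-hydroxy-5-(hydroxymethyl)cyclohexa-2,4-dien-1-yl benzoate F2. Its primary allylic alcohol then directs a Sharpless asymmetric epoxidation of the C1=C6 bond (Ti(OiPr)4, L-(+)-diethyl tartrate, t-BuOOH). This tartrate delivers oxygen to the face anti to the C2 and C3 oxygens. The result should be 20.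

Further compounds
F1 | step 8 | (1S,2R)-5-hydroxy-2-[(4-methoxybenzyl)oxy]-3-{[(4-methoxybenzyl)oxy]methyl}cyclohex-3-en-1-yl benzoate (both C5 epimers) | COc1ccc(COCC2=CC(O)C[C@H](OC(=O)c3ccccc3)[C@@H]2OCc2ccc(OC)cc2)cc1
F2 | step 9 | (1S,6R)-6-hydroxy-5-(hydroxymethyl)cyclohexa-2,4-dien-1-yl benzoate | OCC1=CC=C[C@H](OC(=O)c2ccccc2)[C@@H]1O
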